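## The problem

Xenicane numbering is used throughout: acetal carbon C1, ring oxygen O2, enol ether C3=C4, ring-fusion carbons C4a and C11a, carbocycle C5 to C11, methyl C18 on C7, methylene C19 on C11, side chain C12 to C15.

The target 33 is a trans-fused cyclonona[c]pyran. The pyran holds an acetoxy acetal at C1 and an enol ether C3=C4. The nine-membered carbocycle holds a tertiary carbinol at C7, a cis 8,9-epoxide and an exocyclic methylene at C11. C4 carries a chain with acetates at C12 and C13 and a trisubstituted 14,15-epoxide.

The nine stereocentres fall into three groups that cannot control one another: C1/C11a/C4a on the pyran, C7/C8/C9 on the carbocycle and C12/C13/C14 on the chain. C7 is separated from C4a by the methylenes C5 and C6, and C12 from C4a by the sp2 carbon C4. Inside each group relay is possible. C11a sits trans to C4a, C1 is anomeric, the C7 hydroxyl can deliver oxygen to C8=C9, and a C12 hydroxyl can direct oxidation of C13=C14. C7 is therefore best bought from the chiral pool, and C4a and C12 must come from reagents.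

The nine-membered ring is the hard ring to close. The acetal acetate and the two ester acetates exclude hydride, organometallic and basic steps once they are in place. The enol ether becomes electron-rich and acid-labile as soon as C12 is sp3, and C12 is then an ionisable allylic position. So every C=C oxidation has to be done while C12 is still a carbonyl, or with a hydroxyl-directed reagent.

The feature that allows a convergent key step is the ring O2–C1–C11a–C4a–C4=C3 with an acyl-level carbon on C4. It is the adduct of a 2-formylacrylate oxadiene (O=C3–C4=C4a) and an enol ether (C1=C11a).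

## Retrosynthesis

**Acetates last.** Target 33 is traced to lactol 32, silyl acetal 31 and diol 30 by cutting only the three acyl–oxygen bonds. Acetates would not survive the reductions and the base used earlier, so C1 travels as a triisopropylsilyl acetal. The forward steps must acylate two secondary hydroxyls beside a tertiary one, and must free and acylate C1–OH without breaking the C1–O bond.

**14,15-Epoxide by epoxide migration.** Diol 30 is traced to the 13,14-epoxy alcohol 28 through triol 29 (Payne retron; the O–C14 bond is exchanged). Direct epoxidation of a C14=C15 alkene was rejected: the electron-rich enol ether would compete, and hydroxyl direction from C13 would give the wrong relative configuration. Inversion at C14 converts the anti epoxy alcohol from a Sharpless epoxidation into the required 12,13-anti-13,14-anti array. Epoxy alcohol 28 comes from (E)-allylic alcohol 27, which comes from propargylic alcohol 26. Cutting C12–C13 gives aldehyde 23 and the commercial alkyne 24; the forward addition must set C12 under reagent control.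

**C12 oxidation level and the 8,9-epoxide.** Aldehyde 23 goes back through alcohol 22 to ester 21, and 21 to alkene 20 by removing the epoxide oxygen. The epoxidation is placed at the ester stage because the enol ether is then an unreactive β-alkoxyacrylate and the only allylic alcohol is C7–OH.

**Methylene and nine-membered ring.** Alkene 20 comes from ketone 19 and that from carbinol 18. Cutting C8=C9 of 18 gives diene 17, and cutting C10–C11 gives aldehyde 16 and an allyl nucleophile. Ring closure is put before the methylenation on purpose. A 1,1-disubstituted alkene at C11 would offer metathesis a far easier seven-membered closure (C8 to C11) than the nine-membered one. The ring closure must give the Z alkene, which the ring size enforces.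

**Arm adjustment.** Aldehyde 16 goes back to diol 15 and to the bis-triethylsilyl ether 14. Triethylsilyl on both C7–O and C11–O lets one reagent free both, and C7–OH stays free afterwards to assist metathesis and to direct the epoxidation.

**Key disconnection.** Pyran 14 is cut at C4a–C11a and C1–O2 into oxadiene 7 (fragment 1) and (E)-silyl enol ether 13 (fragment 2). Against a stepwise 1,5-dicarbonyl/lactol construction, or building the pyran onto a preformed carbocycle, this cut is convergent. It makes the ring and three stereocentres at once and leaves three differentiated handles: the C8 vinyl, C11–O and the C12 ester. The forward reaction must select one face of C4a, place C11 trans to C5 and put the C1 oxygen cis to C5. A silyl rather than an alkyl enol ether is used so that the acetal can be unmasked at the end with buffered fluoride.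

**Fragment 1.** Alkylidene 7 is cut at C4=C4a into aldehyde 4 and methyl formylacetate 6 (Knoevenagel). Aldehyde 4 comes from (S)-linalool 1 through its silyl ether 2 by cleavage of the trisubstituted alkene, so C7 and the C8 vinyl group are bought. Formylacetate 6 comes from acetal 5.

**Fragment 2.** Enol ether 13 goes back through alcohol 12 and enal 11 to sodium malonaldehyde 10 and 1,1,3,3-tetramethoxypropane 8. Silylation of a 3-oxygenated propanal would give mainly the Z enol ether. O-silylation of the extended malonaldehyde enolate fixes the E geometry, and the geometry is what places C11 trans to C5.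

## Roads not taken

**Alternative 1:** De Mayo ring expansion. The cut removes C8 and C9 (bonds C7–C8 and C9–C10) and leads to the pyran-fused cycloheptane-1,3-dione A1. In the forward sense the enol of A1 adds acetylene under irradiation to give cyclobutene A2, and retro-aldol cleavage of C7–C10 opens it to the Z-enedione A3.

- Merits: the medium ring arises by strain-driven expansion of an easily made seven-membered ring, and the Z geometry is dictated by the cyclobutene. On ring formation this road is better than a nine-membered metathesis.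
- Weak points: the two enol tautomers of A1 lead to regioisomeric enediones. Acetylene is a poor partner in enol [2+2] photoadditions. The β-alkoxyacrylate is itself a chromophore. A3 then needs a chemoselective and stereoselective methyl addition at C7 beside the C11 ketone, with only a flexible ring to control the new tertiary carbinol.
- Comparison: the chosen plan sets against the better ring formation a C7 centre of secure configuration from linalool and two arms that never need to be told apart.

**Alternative 2:** Indium Barbier closure at C9–C10. The cut gives bromo aldehyde A4, which has a 2-(bromomethyl)allyl unit on C11a and a C9 aldehyde next to a free C8 hydroxyl. Indium metal (In) inserts into the C–Br bond and the allyl–In species adds to the aldehyde under chelation, giving triol A5.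

- Merits: a polar C–C ring closure that tolerates water and free hydroxyls, C9 set by chelation, and the C11 methylene arriving with the ring. It needs no C11 ketone, so the methylenation and the base-sensitive β,γ-unsaturated ketone of the chosen plan are avoided; in that respect it is better.
- Weak points: A4 needs C8 and C9 oxidised stereoselectively before closure, and carries an α-hydroxy aldehyde and an allylic bromide on the sensitive pyran. A5 still has to be turned into the epoxide by selective activation of C9–OH and displacement by C8–O.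
- Comparison: the chosen plan uses the linalool vinyl group as it stands and installs the epoxide in one directed step.

**Alternative 3:** Chromium-mediated closure at C7–C8. The cut gives keto (Z)-vinyl iodide A6. CrCl2 with catalytic NiCl2 generates the C8–Cr bond, which adds to the C7 methyl ketone to give allylic alcohol A7, the same compound as 20 of the chosen route.

- Merits: the alkene geometry is fixed beforehand and no metathesis is needed; on geometry it is at least as safe as the chosen plan, and it converges on the same intermediate.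
- Weak points: ketones are sluggish acceptors in this reaction, more so in a medium-ring closure. C7 would be created in the closure with only the remote C4a to bias it. The Z-iodoalkene arm has to be built on C11 after the methylene.
- Comparison: the chosen plan carries C7 in from the chiral pool and uses its free hydroxyl twice, to help the metathesis and to direct the epoxidation.

Key step: step 9

Assumption: (S)-linalool of high enantiomeric purity (at least 98% ee) is used; any (R)-linalool would appear after step 9 as the C7-epimeric series.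

## Route

Step 1
Reactants: 1 (S)-linalool
Product: 2 (S)-linalool triethylsilyl ether
Conditions: Et3SiOTf, 2,6-lutidine, CH2Cl2, −78 → 0 °C
Reagents that add atoms: triethylsilyl trifluoromethanesulfonate, CC[Si](CC)(CC)OS(=O)(=O)C(F)(F)F
Why: Silylation of a tertiary alcohol with a silyl triflate and a hindered base; the ether prevents lactol formation in 4 and oxa-Michael closure onto the alkylidene of 7, and no stereocentre is touched.

Step 2
Reactants: 2 (S)-linalool triethylsilyl ether
Product: 4 (S)-4-methyl-4-(triethylsilyloxy)hex-5-enal, via secondary ozonide 3 (not isolated)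
Conditions: O3, CH2Cl2, −78 °C, Sudan Red 7B as end-point indicator; then PPh3, −78 °C → rt
Reagents that add atoms: ozone, [O-][O+]=O
Why: Chemoselective ozonolysis: the electron-rich trisubstituted alkene is consumed well before the monosubstituted vinyl group (the dye marks the end point), and PPh3 reduces the ozonide to the aldehyde.

Step 3
Reactants: 5 methyl 3,3-dimethoxypropanoate
Product: 6 methyl 3-oxopropanoate (methyl formylacetate)
Conditions: CF3CO2H, H2O, CH2Cl2, 0 °C → rt; extracted and used at once
Reagents that add atoms: water, O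
Why: Acid hydrolysis of a dimethyl acetal; the β-formyl ester self-condenses on standing and is therefore taken on directly.

Step 4
Reactants: 4 (S)-4-methyl-4-(triethylsilyloxy)hex-5-enal; 6 methyl 3-oxopropanoate
Product: 7 alkylidene formylacetate (fragment 1)
Conditions: piperidine (10 mol %), AcOH (10 mol %), 4 Å molecular sieves, CH2Cl2, 0 °C; short silica plug, used without storage
Reagents that add atoms: none
Why: Knoevenagel condensation through the iminium ion; the two alkylidene isomers interconvert under the amine/acid conditions and, as with alkylidene acetoacetates, the isomer with the chain cis to the ester and trans to the formyl group should dominate.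

Step 5
Reactants: 8 1,1,3,3-tetramethoxypropane
Product: 10 sodium (E)-3-oxoprop-1-en-1-olate, via malonaldehyde 9 (not isolated)
Conditions: 1 M aq HCl, 40 °C; then aq NaOH to pH 10, 0 °C; evaporation, recrystallisation from EtOH
Reagents that add atoms: water, O; sodium hydroxide, [Na+].[OH-]
Why: Hydrolysis of the bis-acetal and neutralisation to the stable enolate salt, which adopts the extended E geometry.

Step 6
Reactants: 10 sodium (E)-3-oxoprop-1-en-1-olate
Product: 11 (E)-3-(triisopropylsilyloxy)prop-2-enal
Conditions: i-Pr3SiCl, DMF, 0 °C → rt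
Reagents that add atoms: chlorotriisopropylsilane, CC(C)[Si](Cl)(C(C)C)C(C)C
Why: O-silylation of the malonaldehyde enolate, analogous to its O-acylation to trans-3-acyloxyacroleins; the E geometry of the later dienophile is fixed here.

Step 7
Reactants: 11 (E)-3-(triisopropylsilyloxy)prop-2-enal
Product: 12 (E)-3-(triisopropylsilyloxy)prop-2-en-1-ol
Conditions: i-Bu2AlH, CH2Cl2, −78 °C; aq potassium sodium tartrate
Reagents that add atoms: none
Why: 1,2-Reduction of an enal by i-Bu2AlH; the hindered silyl enol ether and its geometry are not affected and the work-up stays basic.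

Step 8
Reactants: 12 (E)-3-(triisopropylsilyloxy)prop-2-en-1-ol
Product: 13 (E)-3-(triethylsilyloxy)-1-(triisopropylsilyloxy)prop-1-ene (fragment 2)
Conditions: Et3SiCl, imidazole, CH2Cl2, 0 °C
Reagents that add atoms: chlorotriethylsilane, CC[Si](Cl)(CC)CC
Why: Silylation of a primary alcohol under buffered conditions that the acid-sensitive enol ether tolerates; triethylsilyl is chosen so that one later reagent frees C11–O and C7–O together.

Step 9
Reactants: 7 alkylidene formylacetate (fragment 1); 13 (E)-silyl enol ether (fragment 2)
Product: 14 2-silyloxy-3,4-dihydro-2H-pyran-5-carboxylate carrying both arms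
Conditions: Cu(OTf)2 (10 mol %), t-Bu-box (11 mol %) of the handedness required for 14, 4 Å molecular sieves, CH2Cl2, −78 → −40 °C
Reagents that add atoms: none
Why: Inverse-electron-demand hetero-Diels–Alder union of the 2-formylacrylate oxadiene (O=C3–C4=C4a) with the enol ether (C1=C11a); the closest known reactions are the cycloadditions of alkylidene 1,3-dicarbonyl compounds with enol ethers and the Cu(OTf)2–bis(oxazoline)-catalysed additions of enol silanes to chelating unsaturated carbonyl compounds. Divalent copper binds the formyl and ester oxygens and lowers the LUMO; this six-membered chelate holds both carbonyls s-trans to the alkylidene, so bond formation should be strongly asynchronous, C4a–C11a first and then O2–C1 by collapse of the copper-bound formyl enolate onto the silyloxocarbenium carbon within the ion pair (a concerted endo [4+2] of the s-cis oxadiene under one-point binding would give the same adduct). The pyran therefore closes as a formal [4+2], the second bond being a 6-exo-trig attack of the enolate oxygen on C1. C4a is set by the ligand, whose tert-butyl groups leave one face of the bound alkylidene open; C7 is too remote to contribute. C11a follows from the E geometry of 13 and the compact endo approach, which places C11 trans to C5, and C1 is set in the ring closure with the silyloxy group cis to C5 and axial. The step needs face selectivity at C4a, regioselectivity (secured by the matched polarity of nucleophilic C11a and electrophilic C4a) and retention of the enol ether geometry; low temperature and sieves suppress the uncatalysed reaction and hydrolysis of 13. Because C7 is fixed, the wrong face gives a diastereomer of 14 and not its enantiomer, so the sense of induction is read on the first run.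

Step 10
Reactants: 14 pyran bis-triethylsilyl ether
Product: 15 pyran diol
Conditions: HF·pyridine, pyridine, THF, 0 °C → rt
Reagents that add atoms: none
Why: Fluoride cleavage of silyl ethers graded by bulk at silicon: both triethylsilyl ethers are removed, while the triisopropylsilyl acetal (hindered silicon, acetal deactivated by the β-alkoxyacrylate) should remain.

Step 11
Reactants: 15 pyran diol
Product: 16 C11 aldehyde
Conditions: Dess–Martin periodinane, NaHCO3, CH2Cl2, 0 °C
Reagents that add atoms: none
Why: Dess–Martin oxidation of the primary alcohol (the tertiary one is inert); the buffered, non-basic medium keeps C11a, now α to an aldehyde and β to two oxygens, from epimerising or eliminating.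

Step 12
Reactants: 16 C11 aldehyde
Product: 17 homoallylic alcohol (both C11 epimers)
Conditions: CH2=CHCH2MgBr (3 equiv), THF, −78 °C; aq NH4Cl
Reagents that add atoms: allylmagnesium bromide, C=CC[Mg]Br
Why: Grignard addition; the allyl reagent adds at −78 °C faster than it enolises the aldehyde and does not touch the vinylogous carbonate ester, and the new carbinol centre is removed again in step 14.

Step 13
Reactants: 17 homoallylic alcohol
Product: 18 nine-membered (Z)-cyclononene diol
Conditions: RuCl2(=CHPh)(PCy3)(H2IMes) (second-generation Grubbs catalyst, 10 mol %), 1,4-benzoquinone (20 mol %), toluene (1 mM), 80 °C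
Reagents that add atoms: none
Why: Ring-closing metathesis of the only two reactive alkenes (C8 vinyl and C9 allyl terminus); the free tertiary allylic hydroxyl assists loading at the hindered vinyl group, high dilution favours cyclisation, and the nine-membered ring can only hold the Z alkene comfortably. It is run before methylenation because a C11 1,1-disubstituted alkene would open a faster seven-membered closure.

Step 14
Reactants: 18 cyclononene diol
Product: 19 C11 ketone
Conditions: Dess–Martin periodinane, NaHCO3, CH2Cl2, 0 °C
Reagents that add atoms: none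
Why: Dess–Martin oxidation of the secondary alcohol, in which both C11 epimers converge; the neutral conditions keep the β,γ-unsaturated ketone out of conjugation and leave C11a in its trans arrangement.

Step 15
Reactants: 19 C11 ketone
Product: 20 11-methylidene bicycle
Conditions: Zn, CH2Br2, TiCl4, THF (Takai–Lombardo reagent, preformed at 0 °C); then 19, CH2Cl2, 0 °C → rt
Reagents that add atoms: dibromomethane, BrCBr
Why: Takai–Lombardo methylenation; the non-basic gem-dimetallic reagent converts enolisable β,γ-unsaturated ketones into methylene compounds without alkene migration or epimerisation and leaves the ester alone.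

Step 16
Reactants: 20 11-methylidene bicycle
Product: 21 8,9-epoxy alcohol
Conditions: VO(acac)2 (5 mol %), t-BuOOH (decane), CH2Cl2, 0 °C
Reagents that add atoms: tert-butyl hydroperoxide, CC(C)(C)OO
Why: Hydroxyl-directed epoxidation: the C7–O–V alkylperoxide delivers oxygen to C8=C9 on the face of the C7 hydroxyl, giving the cis epoxy alcohol (8R,9R). The C11 methylene has no allylic hydroxyl and the enol ether is still an electron-poor β-alkoxyacrylate, so neither reacts.

Step 17
Reactants: 21 8,9-epoxy alcohol ester
Product: 22 C12 allylic alcohol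
Conditions: i-Bu2AlH (4 equiv), CH2Cl2, −78 °C; aq potassium sodium tartrate; Et3N-deactivated silica
Reagents that add atoms: none
Why: i-Bu2AlH reduction of the β-alkoxyacrylate to the primary allylic alcohol; at −78 °C the epoxide and the silyl acetal are inert.

Step 18
Reactants: 22 C12 allylic alcohol
Product: 23 C12 aldehyde
Conditions: MnO2, CH2Cl2, rt
Reagents that add atoms: none
Why: MnO2 oxidises only the allylic primary alcohol and returns the enol ether to a stable vinylogous formate.

Step 19
Reactants: 23 C12 aldehyde; 24 3-methyl-3-(trimethylsilyloxy)but-1-yne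
Product: 26 C12 propargylic alcohol, via methylzinc acetylide 25 (not isolated)
Conditions: Me2Zn, (S,S)-ProPhenol (20 mol %), Ph3P=O (40 mol %), toluene, 0 °C → rt
Reagents that add atoms: none
Why: Catalytic enantioselective addition of an alkynylzinc to an α,β-unsaturated aldehyde; the chiral zinc–ProPhenol complex, not the distant ring centres, sets C12 by addition to the Si face of the formyl group. The sense is checked by Mosher ester analysis and the enantiomeric ligand is used if required.

Step 20
Reactants: 26 C12 propargylic alcohol
Product: 27 (E)-allylic alcohol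
Conditions: NaAlH2(OCH2CH2OMe)2, THF, 0 °C; aq potassium sodium tartrate
Reagents that add atoms: none
Why: trans-Hydroalumination of the propargylic alkoxide and protonolysis give only the E alkene. The ring epoxide is cis to its neighbouring alkoxide and so cannot receive hydride intramolecularly from the backside.

Step 21
Reactants: 27 (E)-allylic alcohol
Product: 28 13,14-epoxy alcohol
Conditions: Ti(O-i-Pr)4, D-(−)-diisopropyl tartrate, t-BuOOH, 4 Å molecular sieves, CH2Cl2, −20 °C
Reagents that add atoms: tert-butyl hydroperoxide, CC(C)(C)OO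
Why: Sharpless asymmetric epoxidation of a secondary allylic alcohol in the matched sense, giving the anti epoxy alcohol (13R,14S). The tartrate that is matched for C13=C14 is mismatched for the enol ether C3=C4 on the other side of the same carbinol, which is the basis for leaving the enol ether untouched.

Step 22
Reactants: 28 13,14-epoxy alcohol
Product: 30 12,13-diol 14,15-epoxide, via epoxy triol 29 (not isolated)
Conditions: K2CO3, MeOH, 0 °C → rt
Reagents that add atoms: none
Why: Methanolysis of the trimethylsilyl ether, then Payne rearrangement: the tertiary C15 alkoxide opens the epoxide at C14 with inversion (3-exo-tet) to give the more substituted 14,15-epoxide and the secondary C13 alkoxide. The equilibrium is driven by epoxide substitution and the gem-dimethyl effect; the ring epoxy alcohol is cis and cannot rearrange.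

Step 23
Reactants: 30 12,13-diol 14,15-epoxide
Product: 31 12,13-diacetate
Conditions: Ac2O, pyridine, DMAP (5 mol %), CH2Cl2, 0 °C
Reagents that add atoms: acetic anhydride, CC(=O)OC(C)=O
Why: Acylation of the two secondary hydroxyls; the tertiary C7 hydroxyl is not acylated under these conditions, and the C12 carbinol is protected before the acetal is opened.

Step 24
Reactants: 31 12,13-diacetate
Product: 32 C1 lactol
Conditions: Bu4NF, AcOH (1:1), THF, 0 °C
Reagents that add atoms: none
Why: Buffered fluoride cleaves the Si–O bond of the silyl acetal and leaves the C1–O bond, the acetates and both epoxides intact, so the lactol keeps the C1 configuration set in step 9.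

Step 25
Reactants: 32 C1 lactol
Product: 33 target (CNP0134792.1)
Conditions: Ac2O, Et3N, DMAP (5 mol %), CH2Cl2, −20 → 0 °C
Reagents that add atoms: acetic anhydride, CC(=O)OC(C)=O
Why: O-Acylation of the lactol with retention at C1. If the anomers equilibrate, the axial acetate trans to C11 (the target configuration) is also the anomerically favoured one, and the tertiary C7 hydroxyl again stays free.

## Compound list

1 | (S)-linalool, (3S)-3,7-dimethylocta-1,6-dien-3-ol | C=C[C@@](C)(O)CCC=C(C)C | starting material
2 | (3S)-3,7-dimethyl-3-(triethylsilyloxy)octa-1,6-diene | C=C[C@@](C)(O[Si](CC)(CC)CC)CCC=C(C)C | intermediate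
3 | secondary ozonide of 2, 3,3-dimethyl-5-[(3S)-3-methyl-3-(triethylsilyloxy)pent-4-en-1-yl]-1,2,4-trioxolane | C=C[C@@](C)(O[Si](CC)(CC)CC)CCC1OOC(C)(C)O1 | intermediate
4 | (4S)-4-methyl-4-(triethylsilyloxy)hex-5-enal | C=C[C@@](C)(O[Si](CC)(CC)CC)CCC=O | intermediate
5 | methyl 3,3-dimethoxypropanoate | COC(CC(=O)OC)OC | starting material
6 | methyl 3-oxopropanoate | O=CCC(=O)OC | intermediate
7 | methyl (2Z,6S)-2-formyl-6-methyl-6-(triethylsilyloxy)octa-2,7-dienoate (fragment 1) | C=C[C@@](C)(O[Si](CC)(CC)CC)CC/C=C(/C=O)C(=O)OC | intermediate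
8 | 1,1,3,3-tetramethoxypropane | COC(CC(OC)OC)OC | starting material
9 | malonaldehyde (propanedial) | O=CCC=O | intermediate
10 | sodium (E)-3-oxoprop-1-en-1-olate | [Na+].[O-]/C=C/C=O | intermediate
11 | (E)-3-(triisopropylsilyloxy)prop-2-enal | O=C/C=C/O[Si](C(C)C)(C(C)C)C(C)C | intermediate
12 | (E)-3-(triisopropylsilyloxy)prop-2-en-1-ol | OC/C=C/O[Si](C(C)C)(C(C)C)C(C)C | intermediate
13 | (E)-3-(triethylsilyloxy)-1-(triisopropylsilyloxy)prop-1-ene (fragment 2) | CC[Si](CC)(CC)OC/C=C/O[Si](C(C)C)(C(C)C)C(C)C | intermediate
14 | methyl (2R,3R,4S)-4-[(3S)-3-methyl-3-(triethylsilyloxy)pent-4-en-1-yl]-3-[(triethylsilyloxy)methyl]-2-(triisopropylsilyloxy)-3,4-dihydro-2H-pyran-5-carboxylate | C=C[C@@](C)(O[Si](CC)(CC)CC)CC[C@@H]1C(C(=O)OC)=CO[C@H](O[Si](C(C)C)(C(C)C)C(C)C)[C@H]1CO[Si](CC)(CC)CC | intermediate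
15 | methyl (2R,3R,4S)-3-(hydroxymethyl)-4-[(3S)-3-hydroxy-3-methylpent-4-en-1-yl]-2-(triisopropylsilyloxy)-3,4-dihydro-2H-pyran-5-carboxylate | C=C[C@@](C)(O)CC[C@@H]1C(C(=O)OC)=CO[C@H](O[Si](C(C)C)(C(C)C)C(C)C)[C@H]1CO | intermediate
16 | methyl (2R,3R,4S)-3-formyl-4-[(3S)-3-hydroxy-3-methylpent-4-en-1-yl]-2-(triisopropylsilyloxy)-3,4-dihydro-2H-pyran-5-carboxylate | C=C[C@@](C)(O)CC[C@@H]1C(C(=O)OC)=CO[C@H](O[Si](C(C)C)(C(C)C)C(C)C)[C@H]1C=O | intermediate
17 | methyl (2R,3R,4S)-3-(1-hydroxybut-3-en-1-yl)-4-[(3S)-3-hydroxy-3-methylpent-4-en-1-yl]-2-(triisopropylsilyloxy)-3,4-dihydro-2H-pyran-5-carboxylate (both carbinol epimers) | C=C[C@@](C)(O)CC[C@@H]1C(C(=O)OC)=CO[C@H](O[Si](C(C)C)(C(C)C)C(C)C)[C@H]1C(O)CC=C | intermediate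
18 | methyl (1R,4aS,7S,8Z,11aR)-7,11-dihydroxy-7-methyl-1-(triisopropylsilyloxy)-1,4a,5,6,7,10,11,11a-octahydrocyclonona[c]pyran-4-carboxylate (both C11 epimers) | OC1C/C=C\[C@@](C)(O)CC[C@@H]2C(C(=O)OC)=CO[C@H](O[Si](C(C)C)(C(C)C)C(C)C)[C@@H]12 | intermediate
19 | methyl (1R,4aS,7S,8Z,11aS)-7-hydroxy-7-methyl-11-oxo-1-(triisopropylsilyloxy)-1,4a,5,6,7,10,11,11a-octahydrocyclonona[c]pyran-4-carboxylate | O=C1C/C=C\[C@@](C)(O)CC[C@@H]2C(C(=O)OC)=CO[C@H](O[Si](C(C)C)(C(C)C)C(C)C)[C@@H]12 | intermediate
20 | methyl (1R,4aS,7S,8Z,11aR)-7-hydroxy-7-methyl-11-methylidene-1-(triisopropylsilyloxy)-1,4a,5,6,7,10,11,11a-octahydrocyclonona[c]pyran-4-carboxylate | C=C1C/C=C\[C@@](C)(O)CC[C@@H]2C(C(=O)OC)=CO[C@H](O[Si](C(C)C)(C(C)C)C(C)C)[C@@H]12 | intermediate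
21 | methyl (1R,4aS,7S,8R,9R,11aR)-8,9-epoxy-7-hydroxy-7-methyl-11-methylidene-1-(triisopropylsilyloxy)-1,4a,5,6,7,8,9,10,11,11a-decahydrocyclonona[c]pyran-4-carboxylate | C=C1C[C@H]2O[C@H]2[C@@](C)(O)CC[C@@H]2C(C(=O)OC)=CO[C@H](O[Si](C(C)C)(C(C)C)C(C)C)[C@@H]12 | intermediate
22 | (1R,4aS,7S,8R,9R,11aR)-8,9-epoxy-4-(hydroxymethyl)-7-methyl-11-methylidene-1-(triisopropylsilyloxy)-1,4a,5,6,7,8,9,10,11,11a-decahydrocyclonona[c]pyran-7-ol | C=C1C[C@H]2O[C@H]2[C@@](C)(O)CC[C@@H]2C(CO)=CO[C@H](O[Si](C(C)C)(C(C)C)C(C)C)[C@@H]12 | intermediate
23 | (1R,4aS,7S,8R,9R,11aR)-8,9-epoxy-7-hydroxy-7-methyl-11-methylidene-1-(triisopropylsilyloxy)-1,4a,5,6,7,8,9,10,11,11a-decahydrocyclonona[c]pyran-4-carbaldehyde | C=C1C[C@H]2O[C@H]2[C@@](C)(O)CC[C@@H]2C(C=O)=CO[C@H](O[Si](C(C)C)(C(C)C)C(C)C)[C@@H]12 | intermediate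
24 | 3-methyl-3-(trimethylsilyloxy)but-1-yne | C#CC(C)(C)O[Si](C)(C)C | starting material
25 | methyl[3-methyl-3-(trimethylsilyloxy)but-1-yn-1-yl]zinc | C[Zn]C#CC(C)(C)O[Si](C)(C)C | intermediate
26 | (1R,4aS,7S,8R,9R,11aR)-8,9-epoxy-4-[(1S)-1-hydroxy-4-methyl-4-(trimethylsilyloxy)pent-2-yn-1-yl]-7-methyl-11-methylidene-1-(triisopropylsilyloxy)-1,4a,5,6,7,8,9,10,11,11a-decahydrocyclonona[c]pyran-7-ol | C=C1C[C@H]2O[C@H]2[C@@](C)(O)CC[C@@H]2C([C@@H](O)C#CC(C)(C)O[Si](C)(C)C)=CO[C@H](O[Si](C(C)C)(C(C)C)C(C)C)[C@@H]12 | intermediate
27 | (1R,4aS,7S,8R,9R,11aR)-8,9-epoxy-4-[(1S,2E)-1-hydroxy-4-methyl-4-(trimethylsilyloxy)pent-2-en-1-yl]-7-methyl-11-methylidene-1-(triisopropylsilyloxy)-1,4a,5,6,7,8,9,10,11,11a-decahydrocyclonona[c]pyran-7-ol | C=C1C[C@H]2O[C@H]2[C@@](C)(O)CC[C@@H]2C([C@@H](O)/C=C/C(C)(C)O[Si](C)(C)C)=CO[C@H](O[Si](C(C)C)(C(C)C)C(C)C)[C@@H]12 | intermediate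
28 | (1R,4aS,7S,8R,9R,11aR)-8,9-epoxy-4-{(R)-hydroxy[(2R,3S)-3-[2-(trimethylsilyloxy)propan-2-yl]oxiran-2-yl]methyl}-7-methyl-11-methylidene-1-(triisopropylsilyloxy)-1,4a,5,6,7,8,9,10,11,11a-decahydrocyclonona[c]pyran-7-ol | C=C1C[C@H]2O[C@H]2[C@@](C)(O)CC[C@@H]2C([C@@H](O)[C@H]3O[C@@H]3C(C)(C)O[Si](C)(C)C)=CO[C@H](O[Si](C(C)C)(C(C)C)C(C)C)[C@@H]12 | intermediate
29 | (1R,4aS,7S,8R,9R,11aR)-8,9-epoxy-4-{(R)-hydroxy[(2R,3S)-3-(2-hydroxypropan-2-yl)oxiran-2-yl]methyl}-7-methyl-11-methylidene-1-(triisopropylsilyloxy)-1,4a,5,6,7,8,9,10,11,11a-decahydrocyclonona[c]pyran-7-ol | C=C1C[C@H]2O[C@H]2[C@@](C)(O)CC[C@@H]2C([C@@H](O)[C@H]3O[C@@H]3C(C)(C)O)=CO[C@H](O[Si](C(C)C)(C(C)C)C(C)C)[C@@H]12 | intermediate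
30 | (1R,2R)-1-[(1R,4aS,7S,8R,9R,11aR)-8,9-epoxy-7-hydroxy-7-methyl-11-methylidene-1-(triisopropylsilyloxy)-1,4a,5,6,7,8,9,10,11,11a-decahydrocyclonona[c]pyran-4-yl]-2-[(2R)-3,3-dimethyloxiran-2-yl]ethane-1,2-diol | C=C1C[C@H]2O[C@H]2[C@@](C)(O)CC[C@@H]2C([C@@H](O)[C@@H](O)[C@H]3OC3(C)C)=CO[C@H](O[Si](C(C)C)(C(C)C)C(C)C)[C@@H]12 | intermediate
31 | 12,13-di-O-acetate of 30 (xenicane positions; C1 triisopropylsilyl acetal, C7 hydroxyl free) | C=C1C[C@H]2O[C@H]2[C@@](C)(O)CC[C@@H]2C([C@@H](OC(C)=O)[C@@H](OC(C)=O)[C@H]3OC3(C)C)=CO[C@H](O[Si](C(C)C)(C(C)C)C(C)C)[C@@H]12 | intermediate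
32 | C1 lactol, (1S,4aS,7S,8R,9R,11aR)-4-[(1R,2R)-1,2-diacetoxy-2-((2R)-3,3-dimethyloxiran-2-yl)ethyl]-8,9-epoxy-7-methyl-11-methylidene-1,4a,5,6,7,8,9,10,11,11a-decahydrocyclonona[c]pyran-1,7-diol (C1 hydroxyl on the face of the former silyloxy group) | C=C1C[C@H]2O[C@H]2[C@@](C)(O)CC[C@@H]2C([C@@H](OC(C)=O)[C@@H](OC(C)=O)[C@H]3OC3(C)C)=CO[C@H](O)[C@@H]12 | intermediate
33 | CNP0134792.1, (1R,4aS,7S,8R,9R,11aR)-1-acetoxy-4-[(1R,2R)-1,2-diacetoxy-2-((2R)-3,3-dimethyloxiran-2-yl)ethyl]-8,9-epoxy-7-methyl-11-methylidene-1,4a,5,6,7,8,9,10,11,11a-decahydrocyclonona[c]pyran-7-ol | C=C1C[C@H]2O[C@H]2[C@@](C)(O)CC[C@@H]2C([C@@H](OC(C)=O)[C@@H](OC(C)=O)[C@H]3OC3(C)C)=CO[C@H](OC(C)=O)[C@@H]12 | target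

## Step count and risks

Total: 25 steps. Longest linear sequence: 21 steps (8 to 33 through steps 5 to 25); from (S)-linalool the count is 20.

**Step 9 (key step).** What may go wrong:
- poor facial selectivity at C4a, because the chelated oxadiene cannot reach the s-cis geometry of a concerted cycloaddition and the two alkylidene isomers need not respond alike to the ligand;
- silyl transfer to the copper enolate in place of ring closure, which would leave an open-chain aldehyde;
- ionisation or hydrolysis of the enol ether by the Lewis acid.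

Fallback (sets out from 7, returns at 15): an amine-catalysed Michael addition and hemiacetal closure. Commercial 3-(tert-butyldimethylsilyloxy)propanal and 7 are combined with (R)-α,α-diphenylprolinol trimethylsilyl ether (enantiomer chosen by analogy with the sense of its aldehyde additions to nitroalkenes). The E enamine adds to C4a; hydrolysis of the iminium ion and closure of the formyl enol onto the aldehyde give the lactol F1 with C11 trans to C5. Silylation of F1 with i-Pr3SiOTf and 2,6-lutidine gives the silyl acetal F2, and HF·pyridine removes the triethylsilyl and tert-butyldimethylsilyl ethers of F2 to reach 15.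

**Step 13 (ring-closing metathesis).** What may go wrong: oligomerisation outrunning the nine-membered closure, slow loading on the hindered C8 vinyl group, alkene migration by ruthenium hydrides, and unequal behaviour of the two C11 epimers.

Fallback (sets out from 17, returns at 19): 17 is first oxidised with Dess–Martin periodinane to the acyclic β,γ-unsaturated ketone F3, a single compound with an sp2 carbon in the chain. The ring is then closed on F3 with the same ruthenium catalyst in the presence of Ti(O-i-Pr)4 to break carbonyl chelation, giving 19 directly.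

**Step 15 (methylenation).** What may go wrong: transannular hemiketal formation between the C7 hydroxyl and the C11 ketone withdrawing the ketone, and ionisation of the tertiary allylic alcohol or of that hemiketal by the Lewis-acidic titanium reagent.

Fallback (sets out from 19, returns at 20): Peterson olefination. Me3SiCH2Li with CeCl3 adds to 19 without enolisation to give the β-hydroxysilane F4, and KH in THF eliminates F4 to 20.

**Step 19 (alkynylation).** What may go wrong: sluggish addition to the deactivated vinylogous formate, insufficient or reversed induction at C12, and interference of the zinc alkoxide of the C7 hydroxyl with the catalyst.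

Fallback (sets out from 23, returns at 26): 24 is deprotonated with n-BuLi and added to 23 at −78 °C, giving 26 together with its C12 epimer F5. The mixture is oxidised with MnO2 to the ynone F6. Corey–Bakshi–Shibata reduction of F6 with (R)-2-methyl-CBS-oxazaborolidine and catecholborane, the alkyne acting as the small group, returns 26.

**Step 21 (asymmetric epoxidation).** What may go wrong: competing oxidation of the electron-rich enol ether C3=C4, which is also allylic to the C12 hydroxyl, and ionisation of the doubly allylic C12 carbinol by the titanium alkoxide.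

Fallback (sets out from 27, returns at 28): 27 is oxidised with MnO2 to the cross-conjugated dienone F7. Nucleophilic (Weitz–Scheffer type) epoxidation with t-BuOOH, La(O-i-Pr)3, BINOL (enantiomer chosen for the 13,14 configuration) and Ph3As=O attacks only the electron-poor C13=C14 and gives the epoxy ketone F8. Chelation-controlled reduction of F8 with Zn(BH4)2 gives the anti epoxy alcohol 28.

## Further compounds

F1 | step 9 | lactol, methyl (3R,4S)-3-[(tert-butyldimethylsilyloxy)methyl]-2-hydroxy-4-[(3S)-3-methyl-3-(triethylsilyloxy)pent-4-en-1-yl]-3,4-dihydro-2H-pyran-5-carboxylate (anomers) | C=C[C@@](C)(O[Si](CC)(CC)CC)CC[C@@H]1C(C(=O)OC)=COC(O)[C@H]1CO[Si](C)(C)C(C)(C)C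
F2 | step 9 | methyl (2R,3R,4S)-3-[(tert-butyldimethylsilyloxy)methyl]-4-[(3S)-3-methyl-3-(triethylsilyloxy)pent-4-en-1-yl]-2-(triisopropylsilyloxy)-3,4-dihydro-2H-pyran-5-carboxylate | C=C[C@@](C)(O[Si](CC)(CC)CC)CC[C@@H]1C(C(=O)OC)=CO[C@H](O[Si](C(C)C)(C(C)C)C(C)C)[C@H]1CO[Si](C)(C)C(C)(C)C
F3 | step 13 | methyl (2R,3S,4S)-3-(but-3-enoyl)-4-[(3S)-3-hydroxy-3-methylpent-4-en-1-yl]-2-(triisopropylsilyloxy)-3,4-dihydro-2H-pyran-5-carboxylate | C=C[C@@](C)(O)CC[C@@H]1C(C(=O)OC)=CO[C@H](O[Si](C(C)C)(C(C)C)C(C)C)[C@H]1C(=O)CC=C
F4 | step 15 | β-hydroxysilane, methyl (8Z)-7,11-dihydroxy-7-methyl-11-[(trimethylsilyl)methyl]-1-(triisopropylsilyloxy)-1,4a,5,6,7,10,11,11a-octahydrocyclonona[c]pyran-4-carboxylate (ring configuration as in 19) | C[Si](C)(C)CC1(O)C/C=C\[C@@](C)(O)CC[C@@H]2C(C(=O)OC)=CO[C@H](O[Si](C(C)C)(C(C)C)C(C)C)[C@@H]12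
F5 | step 19 | C12 epimer of 26, side chain (1R)-1-hydroxy-4-methyl-4-(trimethylsilyloxy)pent-2-yn-1-yl | C=C1C[C@H]2O[C@H]2[C@@](C)(O)CC[C@@H]2C([C@H](O)C#CC(C)(C)O[Si](C)(C)C)=CO[C@H](O[Si](C(C)C)(C(C)C)C(C)C)[C@@H]12
F6 | step 19 | ynone, C4 side chain 4-methyl-4-(trimethylsilyloxy)pent-2-ynoyl on the bicycle of 23 | C=C1C[C@H]2O[C@H]2[C@@](C)(O)CC[C@@H]2C(C(=O)C#CC(C)(C)O[Si](C)(C)C)=CO[C@H](O[Si](C(C)C)(C(C)C)C(C)C)[C@@H]12
F7 | step 21 | dienone, C4 side chain (2E)-4-methyl-4-(trimethylsilyloxy)pent-2-enoyl on the bicycle of 23 | C=C1C[C@H]2O[C@H]2[C@@](C)(O)CC[C@@H]2C(C(=O)/C=C/C(C)(C)O[Si](C)(C)C)=CO[C@H](O[Si](C(C)C)(C(C)C)C(C)C)[C@@H]12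
F8 | step 21 | epoxy ketone, C4 side chain (13S,14S)-13,14-epoxy-12-oxo with C15 trimethylsilyl ether (xenicane positions) on the bicycle of 23 | C=C1C[C@H]2O[C@H]2[C@@](C)(O)CC[C@@H]2C(C(=O)[C@H]3O[C@@H]3C(C)(C)O[Si](C)(C)C)=CO[C@H](O[Si](C(C)C)(C(C)C)C(C)C)[C@@H]12
A1 | alternative 1 | pyran-fused cycloheptane-1,3-dione, methyl 7,9-dioxo-1-(triisopropylsilyloxy)-1,4a,5,6,7,8,9,9a-octahydrocyclohepta[c]pyran-4-carboxylate | O=C1CC(=O)CC[C@@H]2C(C(=O)OC)=CO[C@H](O[Si](C(C)C)(C(C)C)C(C)C)[C@@H]12
A2 | alternative 1 | cyclobutene photoadduct of the enol of A1 with acetylene | O=C1C2C=CC2(O)CC[C@@H]2C(C(=O)OC)=CO[C@H](O[Si](C(C)C)(C(C)C)C(C)C)[C@@H]12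
A3 | alternative 1 | pyran-fused (Z)-cyclononene-1,5-dione, methyl (8Z)-7,11-dioxo-1-(triisopropylsilyloxy)-1,4a,5,6,7,10,11,11a-octahydrocyclonona[c]pyran-4-carboxylate | O=C1C/C=C\C(=O)CC[C@@H]2C(C(=O)OC)=CO[C@H](O[Si](C(C)C)(C(C)C)C(C)C)[C@@H]12
A4 | alternative 2 | bromo aldehyde, methyl 3-(3-bromoprop-1-en-2-yl)-4-(3,4-dihydroxy-3-methyl-5-oxopentyl)-2-(triisopropylsilyloxy)-3,4-dihydro-2H-pyran-5-carboxylate | O=C[C@@H](O)[C@@](C)(O)CC[C@@H]1C(C(=O)OC)=CO[C@H](O[Si](C(C)C)(C(C)C)C(C)C)[C@H]1C(=C)CBr
A5 | alternative 2 | nine-membered 7,8,9-triol fused to the pyran | C=C1C[C@H](O)[C@@H](O)[C@@](C)(O)CC[C@@H]2C(C(=O)OC)=CO[C@H](O[Si](C(C)C)(C(C)C)C(C)C)[C@@H]12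
A6 | alternative 3 | keto (Z)-vinyl iodide, methyl 3-[(4Z)-5-iodopenta-1,4-dien-2-yl]-4-(3-oxobutyl)-2-(triisopropylsilyloxy)-3,4-dihydro-2H-pyran-5-carboxylate | CC(=O)CC[C@@H]1C(C(=O)OC)=CO[C@H](O[Si](C(C)C)(C(C)C)C(C)C)[C@H]1C(=C)C/C=C\I
A7 | alternative 3 | nine-membered Z-allylic tertiary alcohol fused to the pyran (identical with 20) | C=C1C/C=C\[C@@](C)(O)CC[C@@H]2C(C(=O)OC)=CO[C@H](O[Si](C(C)C)(C(C)C)C(C)C)[C@@H]12
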